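**Plan**

- Numbering: chroman-2-one numbering, unprimed for the 5,7-dihydroxy lactone (ring A), primed for the 5,6,7,8-tetrahydroxy lactone (ring B). The target is (3R,4R,3'S,4'R): trans across C3–C4, cis across C3'–C4'.
- Cuts: first the two C–H bonds at C3' and C4' (with the seven O-benzyl bonds), then C3–C3' and C4'–C4a' together. This leaves a 3-bromo lactone A and an acyclic pentaoxygenated aryl 3-arylpropiolate, which fall to a coumarin plus an arylboronic acid (C4–aryl bond) and to a phenol plus an arylpropiolic acid (ester C–O bond).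
- Enabling feature: C3 and C3' are both carbonyl α-carbons, and C3' lies between C2'=O and the aryl-bearing C4', itself bonded to C4a' of the ring B arene. This is the imprint of an α-carbonyl radical adding to an aryl 3-arylpropiolate, with the vinyl radical closing onto the aryl ester.
- Forward order: ring A is made as a coumarin, arylated at C4 and brominated at C3; the ester is assembled separately; ring B closes in the radical step as a 4-arylcoumarin; the last step saturates C3'=C4' and frees the phenols.
- Stereochemistry: C4 from a rhodium/(R)-SEGPHOS conjugate arylation; C3 from radical addition anti to the C4 aryl group; C3' and C4' from syn addition of H2 on the ring B face next to the lactone A carbonyl.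

Key step: step 11

Assumption: (R)-SEGPHOS is taken to give the 4R lactone, as it does with simple coumarins; if the sense is opposite, (S)-SEGPHOS would be used with nothing else changed.

**Route**

Step 1
Reactants: 1 phloroglucinol; 2 ethyl propiolate
Product: 3 5,7-dihydroxycoumarin
Conditions: ZnCl2, dioxane, 95 °C
Reagents that add atoms: none
Why: Pechmann-type condensation in which the very nucleophilic arene adds to the zinc-activated propiolate and the neighbouring phenol lactonises with loss of ethanol; the symmetry of 1 removes any regiochemical question.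

Step 2
Reactants: 3 5,7-dihydroxycoumarin
Product: 4 5,7-bis(benzyloxy)coumarin
Conditions: BnBr, K2CO3, DMF, rt
Reagents that add atoms: benzyl bromide, BrCc1ccccc1
Why: Williamson etherification of both phenols; carbonate does not open the coumarin lactone.

Step 3
Reactants: 4 5,7-bis(benzyloxy)coumarin; 5 4-(benzyloxy)phenylboronic acid
Product: 6 (4R)-5,7-bis(benzyloxy)-4-[4-(benzyloxy)phenyl]chroman-2-one
Conditions: Rh(acac)(C2H4)2 (3 mol %), (R)-SEGPHOS, 5 (excess), dioxane/H2O 10:1, 60 °C
Reagents that add atoms: none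
Why: Hayashi–Miyaura asymmetric 1,4-addition in which the aryl complex of monovalent rhodium inserts the C3=C4 bond on one enantioface and the rhodium enolate is hydrolysed, so C4 (R) is set by the ligand.

Step 4
Reactants: 6 (4R)-5,7-bis(benzyloxy)-4-[4-(benzyloxy)phenyl]chroman-2-one
Product: 8 (4R)-5,7-bis(benzyloxy)-4-[4-(benzyloxy)phenyl]-3-bromochroman-2-one (C3 epimers), via lithium enolate 7 (not isolated)
Conditions: LiN(SiMe3)2, THF, −78 °C; cannulated into BrCl2C–CCl2Br, THF, −78 °C; AcOH quench
Reagents that add atoms: 1,2-dibromo-1,1,2,2-tetrachloroethane, BrC(Cl)(Cl)C(Cl)(Cl)Br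
Why: α-bromination of a lactone enolate with a bromine donor that leaves the electron-rich arenes alone; the C3 configuration does not matter because the next step passes through the planar C3 radical, and C4 is not touched.

Step 5
Reactants: 9 2,3,4-trihydroxybenzaldehyde
Product: 11 benzene-1,2,3,4-tetrol, via aryl formate 10 (not isolated)
Conditions: 30% H2O2, aq NaOH, N2, 0 °C → rt; then aq HCl
Reagents that add atoms: hydrogen peroxide, OO
Why: Dakin oxidation in which the hydroxy-activated aryl group migrates from carbon to oxygen in the peroxide adduct and the formate is hydrolysed in the alkaline medium.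

Step 6
Reactants: 11 benzene-1,2,3,4-tetrol
Product: 12 1,2,3,4-tetrakis(benzyloxy)benzene
Conditions: BnBr, K2CO3, degassed DMF, argon, rt → 60 °C
Reagents that add atoms: benzyl bromide, BrCc1ccccc1
Why: fourfold Williamson etherification, run without air because the polyphenolate is easily oxidised.

Step 7
Reactants: 12 1,2,3,4-tetrakis(benzyloxy)benzene
Product: 13 1-bromo-2,3,4,5-tetrakis(benzyloxy)benzene
Conditions: NBS (1.0 equiv), MeCN, 0 °C
Reagents that add atoms: N-bromosuccinimide, O=C1CCC(=O)N1Br
Why: electrophilic aromatic bromination of a strongly activated arene whose two free positions are equivalent by symmetry.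

Step 8
Reactants: 13 1-bromo-2,3,4,5-tetrakis(benzyloxy)benzene
Product: 16 2,3,4,5-tetrakis(benzyloxy)phenol, via aryllithium 14 (not isolated), via lithium aryltrimethoxyborate 15 (not isolated)
Conditions: n-BuLi, THF, −78 °C; B(OMe)3, −78 → 0 °C; then H2O2, AcOH, 0 °C → rt
Reagents that add atoms: hydrogen peroxide, OO
Why: bromine–lithium exchange, borylation and oxidative aryl shift from boron to oxygen is the standard aryl bromide to phenol conversion, and the exchange at −78 °C outruns deprotonation of the benzyl ethers.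

Step 9
Reactants: 17 1-(benzyloxy)-4-iodobenzene; 18 propiolic acid
Product: 19 3-[4-(benzyloxy)phenyl]propiolic acid
Conditions: Pd(PPh3)4 (cat.), DBU, DMSO, 35 °C; aq HCl work-up
Reagents that add atoms: none
Why: copper-free Sonogashira coupling of the aryl iodide with the terminal alkyne of the propiolate salt on zerovalent palladium, at a temperature where the product does not decarboxylate.

Step 10
Reactants: 19 3-[4-(benzyloxy)phenyl]propiolic acid; 16 2,3,4,5-tetrakis(benzyloxy)phenol
Product: 20 2,3,4,5-tetrakis(benzyloxy)phenyl 3-[4-(benzyloxy)phenyl]propiolate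
Conditions: DCC, DMAP (cat.), CH2Cl2, 0 °C → rt
Reagents that add atoms: none
Why: Steglich esterification, the usual access to aryl 3-arylpropiolates.

Step 11
Reactants: 8 (4R)-5,7-bis(benzyloxy)-4-[4-(benzyloxy)phenyl]-3-bromochroman-2-one; 20 2,3,4,5-tetrakis(benzyloxy)phenyl 3-[4-(benzyloxy)phenyl]propiolate
Product: 21 (3R,4R)-5,7-bis(benzyloxy)-4-[4-(benzyloxy)phenyl]-3-{5,6,7,8-tetrakis(benzyloxy)-4-[4-(benzyloxy)phenyl]-2-oxo-2H-chromen-3-yl}chroman-2-one
Conditions: fac-Ir(ppy)3 (2 mol %), K2HPO4 (2 equiv), 20 (1.5 equiv), degassed DMF, blue LEDs (450 nm), rt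
Reagents that add atoms: none
Why: Photoexcited fac-Ir(ppy)3 reduces the C–Br bond of 8 by single-electron transfer, and the electrophilic, planar C3 radical adds to the alkyne carbon next to the ester of 20 (C3–C3'), a polarity-matched addition that leaves a linear vinyl radical at C4' stabilised by the 4-benzyloxyphenyl group. That radical closes ring B on the aryl ester (C4'–C4a'), either by 6-endo-trig attack at the only free ortho CH or by 5-exo-trig ipso attack followed by a 1,2-acyloxy shift to that same CH; since the four other ring positions all carry oxygen, both paths end in the same 5,6,7,8-tetrakis(benzyloxy)coumarin. The tetravalent iridium complex formed in the first event oxidises the cyclohexadienyl radical, K2HPO4 takes up the proton, and the catalyst returns to its trivalent ground state. The closest known reaction type is the visible-light radical addition–cyclisation of aryl alkynoates with α-bromo carbonyl compounds to 3-alkyl-4-arylcoumarins. C3 is the only new stereocentre: the alkyne should approach the radical anti to the pseudo-axial C4 aryl group, so the 3,4-trans (3R,4R) isomer is expected from either epimer of 8, and C4 is not involved. The step needs regioselective addition at the ester-bearing alkyne carbon and capture of the radical before it is reduced or loses HBr, which the ynoate polarisation, the excess of 20 and the weak, sparingly soluble base are meant to secure.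

Step 12
Reactants: 21 (3R,4R)-5,7-bis(benzyloxy)-4-[4-(benzyloxy)phenyl]-3-{5,6,7,8-tetrakis(benzyloxy)-4-[4-(benzyloxy)phenyl]-2-oxo-2H-chromen-3-yl}chroman-2-one
Product: 23 (3R,4R)-5,7-dihydroxy-4-(4-hydroxyphenyl)-3-[(3S,4R)-5,6,7,8-tetrahydroxy-4-(4-hydroxyphenyl)-2-oxochroman-3-yl]chroman-2-one, via heptaphenol coumarin 22 (not isolated)
Conditions: H2 (5 bar), 10% Pd/C, THF/EtOAc, cat. AcOH, rt → 40 °C; filtration and isolation under argon
Reagents that add atoms: none
Why: heterogeneous hydrogenation first cleaves the seven benzyl ethers and then adds H2 syn across the tetrasubstituted C3'=C4' bond; with C3–H eclipsing the C4' aryl group to relieve allylic strain, C4 of lactone A covers one face of ring B and the lactone A carbonyl lies on the other, so delivery of both hydrogens from the carbonyl-flanked face should set C3' (S) and C4' (R) cis, while C3 and C4 are unchanged under these non-basic conditions.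

**Compound list**

1 | phloroglucinol | Oc1cc(O)cc(O)c1 | starting material
2 | ethyl propiolate | C#CC(=O)OCC | starting material
3 | 5,7-dihydroxycoumarin | O=C1C=Cc2c(O)cc(O)cc2O1 | intermediate
4 | 5,7-bis(benzyloxy)coumarin | O=C1C=Cc2c(OCc3ccccc3)cc(OCc3ccccc3)cc2O1 | intermediate
5 | 4-(benzyloxy)phenylboronic acid | OB(O)c1ccc(OCc2ccccc2)cc1 | starting material
6 | (4R)-5,7-bis(benzyloxy)-4-[4-(benzyloxy)phenyl]chroman-2-one | O=C1Oc2cc(OCc3ccccc3)cc(OCc3ccccc3)c2[C@@H](c2ccc(OCc3ccccc3)cc2)C1 | intermediate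
7 | lithium enolate of 6 (not isolated) | [Li]OC1=C[C@H](c2ccc(OCc3ccccc3)cc2)c2c(OCc3ccccc3)cc(OCc3ccccc3)cc2O1 | intermediate
8 | (4R)-5,7-bis(benzyloxy)-4-[4-(benzyloxy)phenyl]-3-bromochroman-2-one (C3 epimers) | O=C1Oc2cc(OCc3ccccc3)cc(OCc3ccccc3)c2[C@@H](c2ccc(OCc3ccccc3)cc2)C1Br | intermediate
9 | 2,3,4-trihydroxybenzaldehyde | O=Cc1ccc(O)c(O)c1O | starting material
10 | 2,3,4-trihydroxyphenyl formate (not isolated) | O=COc1ccc(O)c(O)c1O | intermediate
11 | benzene-1,2,3,4-tetrol | Oc1ccc(O)c(O)c1O | intermediate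
12 | 1,2,3,4-tetrakis(benzyloxy)benzene | c1cc(OCc2ccccc2)c(OCc2ccccc2)c(OCc2ccccc2)c1OCc1ccccc1 | intermediate
13 | 1-bromo-2,3,4,5-tetrakis(benzyloxy)benzene | Brc1cc(OCc2ccccc2)c(OCc2ccccc2)c(OCc2ccccc2)c1OCc1ccccc1 | intermediate
14 | 2,3,4,5-tetrakis(benzyloxy)phenyllithium (not isolated) | [Li]c1cc(OCc2ccccc2)c(OCc2ccccc2)c(OCc2ccccc2)c1OCc1ccccc1 | intermediate
15 | lithium trimethoxy[2,3,4,5-tetrakis(benzyloxy)phenyl]borate (not isolated) | [Li+].CO[B-](OC)(OC)c1cc(OCc2ccccc2)c(OCc2ccccc2)c(OCc2ccccc2)c1OCc1ccccc1 | intermediate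
16 | 2,3,4,5-tetrakis(benzyloxy)phenol | Oc1cc(OCc2ccccc2)c(OCc2ccccc2)c(OCc2ccccc2)c1OCc1ccccc1 | intermediate
17 | 1-(benzyloxy)-4-iodobenzene | Ic1ccc(OCc2ccccc2)cc1 | starting material
18 | propiolic acid | C#CC(=O)O | starting material
19 | 3-[4-(benzyloxy)phenyl]propiolic acid | OC(=O)C#Cc1ccc(OCc2ccccc2)cc1 | intermediate
20 | 2,3,4,5-tetrakis(benzyloxy)phenyl 3-[4-(benzyloxy)phenyl]propiolate | O=C(C#Cc1ccc(OCc2ccccc2)cc1)Oc1cc(OCc2ccccc2)c(OCc2ccccc2)c(OCc2ccccc2)c1OCc1ccccc1 | intermediate
21 | (3R,4R)-5,7-bis(benzyloxy)-4-[4-(benzyloxy)phenyl]-3-{5,6,7,8-tetrakis(benzyloxy)-4-[4-(benzyloxy)phenyl]-2-oxo-2H-chromen-3-yl}chroman-2-one | O=C1Oc2cc(OCc3ccccc3)cc(OCc3ccccc3)c2[C@@H](c2ccc(OCc3ccccc3)cc2)[C@@H]1C1=C(c2ccc(OCc3ccccc3)cc2)c2c(OCc3ccccc3)c(OCc3ccccc3)c(OCc3ccccc3)c(OCc3ccccc3)c2OC1=O | intermediate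
22 | (3R,4R)-5,7-dihydroxy-4-(4-hydroxyphenyl)-3-[5,6,7,8-tetrahydroxy-4-(4-hydroxyphenyl)-2-oxo-2H-chromen-3-yl]chroman-2-one (not isolated) | O=C1Oc2cc(O)cc(O)c2[C@@H](c2ccc(O)cc2)[C@@H]1C1=C(c2ccc(O)cc2)c2c(O)c(O)c(O)c(O)c2OC1=O | intermediate
23 | (3R,4R)-5,7-dihydroxy-4-(4-hydroxyphenyl)-3-[(3S,4R)-5,6,7,8-tetrahydroxy-4-(4-hydroxyphenyl)-2-oxochroman-3-yl]chroman-2-one | O=C1Oc2cc(O)cc(O)c2[C@@H](c2ccc(O)cc2)[C@@H]1[C@H]1C(=O)Oc2c(O)c(O)c(O)c(O)c2[C@H]1c1ccc(O)cc1 | target

**Count**

Total steps: 12. Longest linear sequence: 7 steps (9 → 11 → 12 → 13 → 16 → 20 → 21 → 23; steps 5, 6, 7, 8, 10, 11, 12).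

**Steps most likely to fail**

Step 11. The hindered secondary C3 radical may be reduced back to the lactone, or the bromide may lose HBr to the 4-arylcoumarin, before addition to the internal alkyne. The ipso adduct may also be oxidised and lose the benzyl group of the para ether, ending in a spirodienone instead of migrating. Fallback: the same two bonds are made in two polar operations. Ester 20 is cyclised with ICl (CH2Cl2, −78 °C; electrophilic 6-endo iodocyclisation onto the free ortho CH) to 5,6,7,8-tetrakis(benzyloxy)-4-[4-(benzyloxy)phenyl]-3-iodocoumarin F1. Bromide 8 is converted with activated zinc in THF into the bromozinc enolate (Reformatsky reagent) F2. F1 and F2 are joined by palladium-catalysed coupling of the zinc enolate (Pd(dba)2, P(t-Bu)3, THF, rt), a Negishi-type α-arylation. The C3 centre, α to the lactone carbonyl, should settle in the trans arrangement, and the route is rejoined at 21.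

Step 12. Hydrogen uptake may stop at the tetrasubstituted, electron-rich alkene after debenzylation, or adsorption may occur on the other face of ring B and give the cis-3'R,4'S isomer. Fallback: from 21, a homogeneous, carbonyl-directed hydrogenation with the cationic iridium complex [Ir(cod)(PCy3)(py)]PF6 (CH2Cl2, H2 50 bar). The metal binds the lactone A carbonyl and delivers H2 to the ring B face syn to it, leaving the benzyl ethers in place and giving the heptabenzyl ether of the target F3. Hydrogenolysis of F3 (H2 1 bar, Pd/C, THF/EtOAc) then returns to 23.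

Step 3. Insertion of the coumarin into the aryl–rhodium bond may be slowed by the peri benzyloxy group at C5, so that protodeboronation of 5 consumes the aryl donor and conversion or enantioselectivity suffers. Fallback: the C4–C4a bond is made by Friedel–Crafts chemistry and the stereocentre by hydride delivery.
- Phloroglucinol 1 and acid 19 are condensed by hydroarylation–lactonisation (Pd(OAc)2 cat., TFA/CH2Cl2, rt) to 4-[4-(benzyloxy)phenyl]-5,7-dihydroxycoumarin F4.
- F4 is benzylated (BnBr, K2CO3, DMF) to 5,7-bis(benzyloxy)-4-[4-(benzyloxy)phenyl]coumarin F5.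
- F5 undergoes copper hydride asymmetric conjugate reduction (Cu(OAc)2, the DTBM-SEGPHOS enantiomer that gives 4R, (EtO)2MeSiH, t-BuOH, toluene), run as a tandem 1,4/1,2-reduction to (4R)-5,7-bis(benzyloxy)-4-[4-(benzyloxy)phenyl]chroman-2-ol F6.
- F6 is oxidised with TEMPO/PhI(OAc)2 back to lactone 6.

**Further compounds**

F1 | step 11 | 5,6,7,8-tetrakis(benzyloxy)-4-[4-(benzyloxy)phenyl]-3-iodo-2H-chromen-2-one | O=C1Oc2c(OCc3ccccc3)c(OCc3ccccc3)c(OCc3ccccc3)c(OCc3ccccc3)c2C(c2ccc(OCc3ccccc3)cc2)=C1I
F2 | step 11 | bromozinc enolate (Reformatsky reagent) of (4R)-5,7-bis(benzyloxy)-4-[4-(benzyloxy)phenyl]chroman-2-one | O=C1Oc2cc(OCc3ccccc3)cc(OCc3ccccc3)c2[C@@H](c2ccc(OCc3ccccc3)cc2)C1[Zn]Br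
F3 | step 12 | (3R,4R)-5,7-bis(benzyloxy)-4-[4-(benzyloxy)phenyl]-3-{(3S,4R)-5,6,7,8-tetrakis(benzyloxy)-4-[4-(benzyloxy)phenyl]-2-oxochroman-3-yl}chroman-2-one | O=C1Oc2cc(OCc3ccccc3)cc(OCc3ccccc3)c2[C@@H](c2ccc(OCc3ccccc3)cc2)[C@@H]1[C@H]1C(=O)Oc2c(OCc3ccccc3)c(OCc3ccccc3)c(OCc3ccccc3)c(OCc3ccccc3)c2[C@H]1c1ccc(OCc2ccccc2)cc1
F4 | step 3 | 4-[4-(benzyloxy)phenyl]-5,7-dihydroxy-2H-chromen-2-one | O=C1C=C(c2ccc(OCc3ccccc3)cc2)c2c(O)cc(O)cc2O1
F5 | step 3 | 5,7-bis(benzyloxy)-4-[4-(benzyloxy)phenyl]-2H-chromen-2-one | O=C1C=C(c2ccc(OCc3ccccc3)cc2)c2c(OCc3ccccc3)cc(OCc3ccccc3)cc2O1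
F6 | step 3 | (4R)-5,7-bis(benzyloxy)-4-[4-(benzyloxy)phenyl]chroman-2-ol (anomers) | OC1Oc2cc(OCc3ccccc3)cc(OCc3ccccc3)c2[C@@H](c2ccc(OCc3ccccc3)cc2)C1
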